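Labdane numbering (C1–C20) is used for ring and side-chain positions throughout; ring A is C1–C5/C10 and ring B is C5–C10.

## The problem

The target (36) is a normal-series labdane: a trans-fused decalin with a C7=C8 alkene, a C9 side chain ending in a (13Z)-3-methylpent-2-enoic acid, and an axial C19 hydroxymethyl group at C4 esterified with angelic acid. Four contiguous stereocentres (C4, C5, C9, C10) must be set, two of them quaternary (C4, C10). The most congested bond is C9–C10, which joins a tertiary carbon bearing the side chain to the quaternary carbon bearing the angular methyl. C5 is the natural control element: if ring B closes onto a ring A that carries only the C5 stereocentre, a chair-like transition state passes its configuration on to C10 and C9. C4 can then be decided on the rigid decalin, where the axial C10 methyl blocks the β-face. Several groups are fragile: the angelate isomerises to the tiglate with nucleophiles, base or heat and is a Michael acceptor; the (Z)-enoic acid must be made geometrically pure; the C7=C8 alkene migrates to C8=C9 under acid; and C5 can epimerise whenever it is α to a carbonyl. The feature that opens the key step is that C10 carries a methyl (C20) and is bonded to C9, which lies β to C7. A ring A exocyclic alkene C10=C20 and a C7 enone (C8=C9) tethered through C5–C6 therefore map onto the target: hydrogen-atom transfer to C20 makes the methyl and a tertiary C10 radical, this radical attacks C9 to close ring B, and the C7 carbonyl remains as the handle for the C7=C8 alkene.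

## Retrosynthesis

**C12–C13.** The acid 36 is unmasked from its 2-(trimethylsilyl)ethyl ester 35, and 35 is cut at the C12–C13 single bond into the primary iodide 30 and the (Z)-iodoenoate 33. A neighbouring cut through C13=C14 (cuprate addition to an ynoate) would need acetylide and alkyllithium chemistry in the presence of the angelate and two more steps. The sp3–sp2 cut takes the (13Z) geometry from a building block in which it is already fixed. The forward coupling must tolerate two esters and retain alkene geometry, which an alkylzinc/palladium coupling does.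

**C19–O and the C12 handle.** Iodide 30 comes from alcohol 29 and silyl ether 28, and the angelate C–O bond is cut to give the neopentyl alcohol 26 and angelic acid (27). The angelate is installed before the side chain is finished because the remaining steps (fluoride, phosphine/iodine, zinc, palladium) are mild enough to carry it. Alcohol 26 is the reduction product of the axial ester 25.

**C4–C18.** Ester 25 is cut at the C4–CH3 bond and traced through the mono-ester 23 to the gem-diester 22. Telling two esters apart by steric accessibility and then deoxygenating a neopentyl carbon is the longer neighbour of this cut. Removing one ester and methylating the enolate from the face opposite the C10 methyl needs two steps and rests on a well-known facial preference. Diester 22 has no C4 stereocentre.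

**C7=C8.** Alkene 22 is taken back through the enol triflate 21 to the 7-ketone 20. The forward step has to enolise the ketone towards C8 without strong base, because 20 is a β-malonyl ketone that could open ring A by retro-Michael reaction.

**C9–C10 (key step).** Ketone 20 is cut at C9–C10, opening ring B to the monocyclic enone 19. This removes one ring and two stereocentres (three counting the transient C8) and leaves C5 as the only stereocentre. Neighbouring cuts of ring B (C5–C6 or C7–C8) would leave the C9–C10 quaternary junction to be made intermolecularly. The forward step asks for chemoselective hydrogen-atom transfer to the 1,1-disubstituted alkene, 6-endo attack at the enone β-carbon and a trans ring fusion.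

**C7–C8.** Enone 19 is cut between the carbonyl carbon and the alkene into aldehyde 13 and the (E)-alkenyl iodide 17, by way of the allylic alcohol 18. The alkene geometry is then fixed in 17 rather than made by an olefination next to ring A. Fragment 17 derives from pent-3-yn-1-ol (14) through silyl ether 15.

**C10=C20 and C3–C4.** Aldehyde 13 is masked as the acetal 12, whose exocyclic alkene comes from ketone 11, alcohol 10 and silyl ether 9. Ring A of 9 is opened at C3–C4, an intramolecular malonate alkylation, to the acyclic chloride 8. A 2,4-dienal that already carries the methylene would invite 1,6-addition in the next cut, so C10 is carried as a protected carbinol and oxidised later.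

**C4–C5.** Acetal 8 is the protected form of aldehyde 7, which is cut at C4–C5 into dimethyl malonate (6) and the γ-silyloxy enal 5. This is the single enantioselective event of the route. Enal 5 comes from cross-metathesis of the allylic silyl ether 3 with crotonaldehyde (4), and 3 from alcohol 2 and 4-chlorobutanal (1).

**Side-chain building block.** Iodoenoate 33 is the ester of (Z)-3-iodobut-2-enoic acid (32), made by hydroiodination of but-2-ynoic acid (31).

## Roads not taken

**Alternative 1:** Ring A is cut at C4–C5 and traced to an ester-enolate Claisen rearrangement of the δ-lactone A1. Its silyl ketene acetal would rearrange on heating through a boat transition state, contracting the lactone to the cyclohexene acid A2 and releasing C19 as a carboxyl group. The merit is real: C4 emerges with methyl and carboxyl already differentiated and correctly placed relative to C5, and the C1=C10 alkene of A2 could later give the same C10 radical. The weak points are that A1 needs an enantioenriched allylic carbinol and a geometrically pure (E)-trisubstituted alkene, and that any leakage from boat to chair erodes C4 and C5 together with no later correction. The step also delivers ring A only, so the C9–C10 bond and ring B remain unsolved and the two-carbon chain at C5 still has to be built into an enone such as 19. In fairness, this road is better than the chosen plan at C4, saving the ester removal and the methylation. The chosen plan sets against it that only one stereocentre is needed before ring B, that it is made catalytically, and that C4 is decided afterwards on a rigid decalin.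

**Alternative 2:** Both rings are cut at once, at C3–C4 and C5–C10, leading to the open-chain tetraene A3. A Lewis-acid-promoted intramolecular Diels–Alder reaction of its (E)-diene with its (E)-enal would give the trans-fused octalin aldehyde A4. This is the most convergent option: two rings and three stereocentres (C4, C5, C10) in one step, no radical chemistry, and the C19 oxygen already in place. Its weaknesses are structural. Both new bonds end at carbons that become quaternary, and the fully substituted diene terminus forces one substituent inside the s-cis conformer. The skipped (Z)-alkene and doubly allylic C6 of A3 are prone to isomerisation under Lewis acid, and C9 has to be set in an acyclic precursor. Afterwards the C1=C2 alkene must be hydrogenated in the presence of C7=C8 and the C18 aldehyde reduced to a methyl group. On ring-forming step economy this road beats the chosen plan. The chosen plan offers a robust cyclisation precursor, stereocentres set one at a time by separately precedented events, and no selective hydrogenation or neopentyl deoxygenation.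

**Alternative 3:** Ring A is cut at C1–C10 and C4–C5 and assembled by an enantioselective Diels–Alder reaction between the quinone A5 and the (Z)-dienyl silyl ether A6. Under a triflimide-activated chiral B-aryl oxazaborolidine this would give the cis-fused enedione A7. Its strength is unmatched among the four plans: both quaternary centres and C5 are set catalytically in one step from achiral partners. The cost comes afterwards. The ring fusion is cis and must be epimerised at C5, and the C6 carbonyl must be deleted. The C9 carbonyl, flanked by quaternary C10, must be converted into a CH bearing the side chain with the β-orientation. The (Z)-substituent of A6 also points inward in the reactive conformer and slows the cycloaddition, and the unsymmetrical quinone must react at the right alkene in the right orientation. This road is better than the chosen plan at early, catalytic control of C4 and C10. The chosen plan installs the C9 side chain in the ring-forming step and carries only one ring B carbonyl, which is then used productively for the C7=C8 alkene.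

Key step: step 13

Assumption: the carbinol carbon that becomes C10 is carried as both configurations through compounds 2–10, since it is planarised in step 7 and the catalyst of step 4 is expected to override it.

## Route

Step 1
Reactants: 1 4-chlorobutanal
Product: 2 6-chlorohex-1-en-3-ol (racemic)
Conditions: CH2=CHMgBr, THF, −78 °C; aq. NH4Cl at −78 °C
Reagents that add atoms: vinylmagnesium bromide, C=C[Mg]Br
Why: Grignard 1,2-addition to an aliphatic aldehyde; the cold quench keeps the alkoxide from displacing the chloride, and the new carbinol centre (later C10) needs no control because it is oxidised in step 7.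

Step 2
Reactants: 2 6-chlorohex-1-en-3-ol
Product: 3 tert-butyl[(6-chlorohex-1-en-3-yl)oxy]dimethylsilane
Conditions: TBSCl, imidazole, DMF, rt
Reagents that add atoms: tert-butyldimethylsilyl chloride, CC(C)(C)[Si](C)(C)Cl
Why: Silylation with imidazole generates no free alkoxide, so the chloride is not displaced; the silyl ether shields the γ-oxygen during steps 3–5.

Step 3
Reactants: 3 tert-butyl[(6-chlorohex-1-en-3-yl)oxy]dimethylsilane; 4 crotonaldehyde
Product: 5 (2E)-4-[(tert-butyldimethylsilyl)oxy]-7-chlorohept-2-enal
Conditions: second-generation Hoveyda–Grubbs catalyst (3 mol %), CH2Cl2, 40 °C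
Reagents that add atoms: none
Why: Olefin cross-metathesis of an allylic silyl ether with an enal partner, driven by loss of propene, should give the (E)-enal as the thermodynamic isomer.

Step 4
Reactants: 5 (2E)-4-[(tert-butyldimethylsilyl)oxy]-7-chlorohept-2-enal; 6 dimethyl malonate
Product: 8 dimethyl 2-[(3S)-4-[(tert-butyldimethylsilyl)oxy]-7-chloro-1,1-diethoxyheptan-3-yl]propanedioate, via Michael aldehyde 7 (not isolated)
Conditions: (R)-2-{bis[3,5-bis(trifluoromethyl)phenyl][(trimethylsilyl)oxy]methyl}pyrrolidine (10 mol %), EtOH, 0 °C; then HC(OEt)3, PPTS, rt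
Reagents that add atoms: triethyl orthoformate, CCOC(OCC)OCC
Why: Iminium-ion-catalysed Michael addition of malonate to an enal (Jørgensen-type); on the steric-shielding model the diaryl(silyloxy)methyl group of the (R)-catalyst covers one face of the (E)-iminium ion so that malonate should add to give (3S), the C5 configuration of the target, for either configuration of the silyloxy carbon; acetalisation in the same flask protects the aldehyde from retro-Michael and aldol reactions in step 5.

Step 5
Reactants: 8 dimethyl 2-[(3S)-4-[(tert-butyldimethylsilyl)oxy]-7-chloro-1,1-diethoxyheptan-3-yl]propanedioate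
Product: 9 dimethyl (2S)-3-[(tert-butyldimethylsilyl)oxy]-2-(2,2-diethoxyethyl)cyclohexane-1,1-dicarboxylate
Conditions: NaH, NaI (cat.), THF/DMF, 0 → 60 °C
Reagents that add atoms: none
Why: Intramolecular SN2 C-alkylation of the malonate anion (6-exo-tet, iodide-assisted) closes ring A; the new quaternary carbon C4 carries two identical esters and is therefore not a stereocentre.

Step 6
Reactants: 9 dimethyl (2S)-3-[(tert-butyldimethylsilyl)oxy]-2-(2,2-diethoxyethyl)cyclohexane-1,1-dicarboxylate
Product: 10 dimethyl (2S)-2-(2,2-diethoxyethyl)-3-hydroxycyclohexane-1,1-dicarboxylate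
Conditions: TBAF, AcOH, THF, rt
Reagents that add atoms: none
Why: Fluoride cleavage of the secondary silyl ether; buffering with acetic acid keeps the liberated oxygen from lactonising onto the cis ester and leaves the acetal intact.

Step 7
Reactants: 10 dimethyl (2S)-2-(2,2-diethoxyethyl)-3-hydroxycyclohexane-1,1-dicarboxylate
Product: 11 dimethyl (2S)-2-(2,2-diethoxyethyl)-3-oxocyclohexane-1,1-dicarboxylate
Conditions: Dess–Martin periodinane, pyridine, CH2Cl2, 0 °C → rt
Reagents that add atoms: none
Why: Dess–Martin oxidation under buffered, non-enolising conditions merges both carbinol epimers into one ketone; from here C5 is the only stereocentre and lies α to a carbonyl, so base is avoided.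

Step 8
Reactants: 11 dimethyl (2S)-2-(2,2-diethoxyethyl)-3-oxocyclohexane-1,1-dicarboxylate
Product: 13 dimethyl (2R)-3-methylidene-2-(2-oxoethyl)cyclohexane-1,1-dicarboxylate, via methylidene acetal 12 (not isolated)
Conditions: Zn, CH2Br2, TiCl4, THF (reagent pre-formed, −40 → 5 °C); 11, CH2Cl2, 0 °C → rt; then 1 M HCl, THF, rt
Reagents that add atoms: dibromomethane, BrCBr; water, O
Why: Takai–Lombardo methylenation: the Zn/Ti gem-dimetallic reagent is non-basic, so the ketone becomes the exocyclic alkene without enolisation towards C5 and the esters do not react; the dilute acid of the work-up then hydrolyses the diethyl acetal to the aldehyde (the descriptor changes from S to R only through ligand priorities).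

Step 9
Reactants: 14 pent-3-yn-1-ol
Product: 15 (pent-3-yn-1-yloxy)tri(propan-2-yl)silane
Conditions: TIPSCl, imidazole, DMF, rt
Reagents that add atoms: triisopropylsilyl chloride, CC(C)[Si](Cl)(C(C)C)C(C)C
Why: Standard silylation; the TIPS ether is chosen to survive the organometallic, hydride, Krapcho and enolate steps up to step 20.

Step 10
Reactants: 15 (pent-3-yn-1-yloxy)tri(propan-2-yl)silane
Product: 17 {[(3E)-4-iodopent-3-en-1-yl]oxy}tri(propan-2-yl)silane, via alkenylzirconocene chloride 16 (not isolated)
Conditions: Cp2Zr(H)Cl (2 equiv), THF, 50 °C; then I2, 0 °C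
Reagents that add atoms: iodine, [I][I]
Why: Hydrozirconation of a 2-alkyne is a syn addition in which zirconium ends on the methyl-bearing carbon after equilibration with excess Cp2Zr(H)Cl; iodinolysis with retention gives the (E)-2-iodoalkene, a known sequence for homopropargylic silyl ethers.

Step 11
Reactants: 13 dimethyl (2R)-3-methylidene-2-(2-oxoethyl)cyclohexane-1,1-dicarboxylate; 17 {[(3E)-4-iodopent-3-en-1-yl]oxy}tri(propan-2-yl)silane
Product: 18 dimethyl (2R)-2-[(3E)-2-hydroxy-3-methyl-6-{[tri(propan-2-yl)silyl]oxy}hex-3-en-1-yl]-3-methylidenecyclohexane-1,1-dicarboxylate (both carbinol epimers)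
Conditions: CrCl2, NiCl2 (cat.), DMSO, rt
Reagents that add atoms: none
Why: Nozaki–Hiyama–Kishi coupling: the alkenylchromium species formed under nickel catalysis adds only to the aldehyde, leaving both esters and the exocyclic alkene untouched, and the geometry of 17 is retained; the carbinol centre is removed in step 12.

Step 12
Reactants: 18 dimethyl (2R)-2-[(3E)-2-hydroxy-3-methyl-6-{[tri(propan-2-yl)silyl]oxy}hex-3-en-1-yl]-3-methylidenecyclohexane-1,1-dicarboxylate
Product: 19 dimethyl (2R)-3-methylidene-2-[(3E)-3-methyl-2-oxo-6-{[tri(propan-2-yl)silyl]oxy}hex-3-en-1-yl]cyclohexane-1,1-dicarboxylate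
Conditions: Dess–Martin periodinane, pyridine, CH2Cl2, 0 °C → rt
Reagents that add atoms: none
Why: Dess–Martin oxidation of the allylic alcohol gives the (E)-enone without touching the 1,1-disubstituted alkene; it is run promptly because the free hydroxyl could lactonise onto an ester.

Step 13
Reactants: 19 dimethyl (2R)-3-methylidene-2-[(3E)-3-methyl-2-oxo-6-{[tri(propan-2-yl)silyl]oxy}hex-3-en-1-yl]cyclohexane-1,1-dicarboxylate
Product: 20 dimethyl 7-oxo-12-{[tri(propan-2-yl)silyl]oxy}-13,14,15,16-tetranorlabdane-18,19-dioate (trans-decalin; 5α-H, 8β-H, 9α-H, 10β-CH3)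
Conditions: Fe(acac)3 (0.5 equiv), PhSiH3 (2.5 equiv), EtOH/HOCH2CH2OH 5:1, 60 °C, 0.01 M
Reagents that add atoms: none
Why: Fe(acac)3 and PhSiH3 form an iron hydride that transfers a hydrogen atom to the terminal carbon of the exocyclic alkene, which turns C20 into the angular methyl and leaves a tertiary, nucleophilic radical at C10. This radical adds to C9, the β-carbon of the tethered enone, closing ring B in 6-endo-trig mode; the closest known reaction type is the iron-hydride reductive olefin–enone coupling in its intramolecular form, and the topology is that of the second closure in a radical polyene cyclisation. The resulting C8 α-keto radical is reduced by divalent iron to the enolate and protonated by ethanol, which returns trivalent iron. Attack at C8 (5-exo) would join two fully substituted carbons and leave an unstabilised radical at C9, so the polarity-matched β-attack should dominate. C10 and C9 are set together in a chair-like transition state in which the C5–C6 bond is equatorial on ring A: the tether then reaches the equatorial lobe of the C10 radical, giving the trans fusion with the methyl axial (β), and the (E)-geometry of the enone places the C11 chain equatorial (β) at C9; the only controlling element is C5, because the gem-diester keeps C4 non-stereogenic. C8 is formed as an epimerisable centre (equatorial methyl expected) and is erased in step 14. The step needs hydrogen-atom transfer to the alkene in preference to the enone, which the electron-rich, unhindered 1,1-disubstituted alkene secures, and high dilution suppresses intermolecular coupling.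

Step 14
Reactants: 20 dimethyl 7-oxo-12-{[tri(propan-2-yl)silyl]oxy}-13,14,15,16-tetranorlabdane-18,19-dioate
Product: 21 dimethyl 12-{[tri(propan-2-yl)silyl]oxy}-7-{[(trifluoromethyl)sulfonyl]oxy}-13,14,15,16-tetranorlabd-7-ene-18,19-dioate
Conditions: Tf2O, 2,6-di-tert-butyl-4-methylpyridine, CH2Cl2, 0 °C → rt
Reagents that add atoms: trifluoromethanesulfonic anhydride, O=S(=O)(OS(=O)(=O)C(F)(F)F)C(F)(F)F
Why: Electrophilic O-triflation through the thermodynamically preferred, more substituted enol; no enolate is generated, so the β-malonyl ketone cannot open ring A by retro-Michael reaction, and both C8 epimers converge.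

Step 15
Reactants: 21 dimethyl 12-{[tri(propan-2-yl)silyl]oxy}-7-{[(trifluoromethyl)sulfonyl]oxy}-13,14,15,16-tetranorlabd-7-ene-18,19-dioate
Product: 22 dimethyl 12-{[tri(propan-2-yl)silyl]oxy}-13,14,15,16-tetranorlabd-7-ene-18,19-dioate
Conditions: Pd(OAc)2 (5 mol %), PPh3, Bu3N, HCO2H, DMF, 60 °C
Reagents that add atoms: none
Why: Palladium-catalysed formate reduction of an enol triflate (oxidative addition to zerovalent palladium, formate exchange, loss of CO2, reductive elimination) puts hydrogen on C7 and leaves the alkene where the triflate fixed it.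

Step 16
Reactants: 22 dimethyl 12-{[tri(propan-2-yl)silyl]oxy}-13,14,15,16-tetranorlabd-7-ene-18,19-dioate
Product: 23 methyl 12-{[tri(propan-2-yl)silyl]oxy}-13,14,15,16,18-pentanorlabd-7-en-19-oate (both C4 epimers)
Conditions: LiCl, H2O, DMSO, 150 °C
Reagents that add atoms: none
Why: Krapcho demethoxycarbonylation: chloride dealkylates one methyl ester and the resulting malonate half-ester loses CO2; it does not matter which ester is lost because C4 is reset in step 17.

Step 17
Reactants: 23 methyl 12-{[tri(propan-2-yl)silyl]oxy}-13,14,15,16,18-pentanorlabd-7-en-19-oate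
Product: 25 methyl 12-{[tri(propan-2-yl)silyl]oxy}-13,14,15,16-tetranorlabd-7-en-19-oate (4α-CH3; 4β-CO2CH3), via lithium ester enolate 24 (not isolated)
Conditions: LDA, THF, −78 → 0 °C; MeI, DMPU, −78 °C → rt
Reagents that add atoms: iodomethane, CI
Why: Alkylation of the exocyclic ester enolate: methyl iodide should approach C4 from the α (equatorial) face because the β-face is blocked by the 1,3-diaxial C10 methyl, so the new methyl becomes C18 and the ester ends axial as C19, the classical outcome for 10-methyl-trans-decalin-4-carboxylates.

Step 18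
Reactants: 25 methyl 12-{[tri(propan-2-yl)silyl]oxy}-13,14,15,16-tetranorlabd-7-en-19-oate
Product: 26 12-{[tri(propan-2-yl)silyl]oxy}-13,14,15,16-tetranorlabd-7-en-19-ol
Conditions: LiAlH4, THF, 0 °C → rt
Reagents that add atoms: none
Why: Hydride reduction of the hindered axial ester to the neopentyl alcohol; the silyl ether and the trisubstituted alkene are inert to LiAlH4.

Step 19
Reactants: 26 12-{[tri(propan-2-yl)silyl]oxy}-13,14,15,16-tetranorlabd-7-en-19-ol; 27 angelic acid
Product: 28 12-{[tri(propan-2-yl)silyl]oxy}-13,14,15,16-tetranorlabd-7-en-19-yl (2Z)-2-methylbut-2-enoate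
Conditions: 27, 2,4,6-trichlorobenzoyl chloride, Et3N, toluene, rt; then 26, toluene, 80 °C
Reagents that add atoms: none
Why: Yamaguchi-type esterification through the preformed mixed anhydride of angelic acid, run without a nucleophilic catalyst, is the established way to acylate hindered alcohols with retention of the (Z)-geometry.

Step 20
Reactants: 28 12-{[tri(propan-2-yl)silyl]oxy}-13,14,15,16-tetranorlabd-7-en-19-yl (2Z)-2-methylbut-2-enoate
Product: 29 12-hydroxy-13,14,15,16-tetranorlabd-7-en-19-yl (2Z)-2-methylbut-2-enoate
Conditions: TBAF, AcOH, THF, rt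
Reagents that add atoms: none
Why: Fluoride desilylation of the primary TIPS ether; buffering keeps the angelate from being cleaved or isomerised.

Step 21
Reactants: 29 12-hydroxy-13,14,15,16-tetranorlabd-7-en-19-yl (2Z)-2-methylbut-2-enoate
Product: 30 12-iodo-13,14,15,16-tetranorlabd-7-en-19-yl (2Z)-2-methylbut-2-enoate
Conditions: I2, PPh3, imidazole, CH2Cl2, 0 °C → rt
Reagents that add atoms: iodine, [I][I]
Why: Appel-type iodination: SN2 displacement of the alkoxyphosphonium ion at the unhindered primary carbon under neutral conditions.

Step 22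
Reactants: 31 but-2-ynoic acid
Product: 32 (2Z)-3-iodobut-2-enoic acid
Conditions: NaI, AcOH, 110 °C
Reagents that add atoms: sodium iodide, [Na+].[I-]
Why: Hydroiodination of an ynoic acid with NaI in acetic acid is an anti addition and gives the (Z)-β-iodo acid, with iodine cis to the carboxyl group.

Step 23
Reactants: 32 (2Z)-3-iodobut-2-enoic acid
Product: 33 2-(trimethylsilyl)ethyl (2Z)-3-iodobut-2-enoate
Conditions: Me3SiCH2CH2OH, DCC, DMAP (cat.), CH2Cl2, 0 °C → rt
Reagents that add atoms: 2-(trimethylsilyl)ethanol, C[Si](C)(C)CCO
Why: Steglich esterification; this ester survives organozinc/palladium chemistry and is later removed by fluoride without hydrolysis.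

Step 24
Reactants: 30 12-iodo-13,14,15,16-tetranorlabd-7-en-19-yl (2Z)-2-methylbut-2-enoate; 33 2-(trimethylsilyl)ethyl (2Z)-3-iodobut-2-enoate
Product: 35 2-(trimethylsilyl)ethyl (13Z)-19-{[(2Z)-2-methylbut-2-enoyl]oxy}labda-7,13-dien-15-oate, via alkylzinc iodide 34 (not isolated)
Conditions: Zn, LiCl, THF, 40 °C; then 33, PdCl2(dppf) (5 mol %), THF, rt → 50 °C
Reagents that add atoms: none
Why: Negishi coupling: zinc inserts into the primary C–I bond without touching either ester, and the alkylzinc iodide couples with the alkenyl iodide under palladium catalysis with retention of geometry, so C12 ends cis to the carboxyl carbon (13Z).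

Step 25
Reactants: 35 2-(trimethylsilyl)ethyl (13Z)-19-{[(2Z)-2-methylbut-2-enoyl]oxy}labda-7,13-dien-15-oate
Product: 36 (13Z)-19-{[(2Z)-2-methylbut-2-enoyl]oxy}labda-7,13-dien-15-oic acid
Conditions: TBAF, THF, 0 °C → rt; aq. NH4Cl
Reagents that add atoms: none
Why: Fluoride-induced fragmentation of the 2-(trimethylsilyl)ethyl ester (loss of ethene and Me3SiF) frees the acid under non-hydrolytic conditions that leave the angelate and both alkenes unchanged.

## Compound list

1 | 4-chlorobutanal | ClCCCC=O | starting material
2 | 6-chlorohex-1-en-3-ol (racemic) | C=CC(O)CCCCl | intermediate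
3 | tert-butyl[(6-chlorohex-1-en-3-yl)oxy]dimethylsilane (racemic) | C=CC(CCCCl)O[Si](C)(C)C(C)(C)C | intermediate
4 | crotonaldehyde, (2E)-but-2-enal | C/C=C/C=O | starting material
5 | (2E)-4-[(tert-butyldimethylsilyl)oxy]-7-chlorohept-2-enal (racemic at C4) | O=C/C=C/C(CCCCl)O[Si](C)(C)C(C)(C)C | intermediate
6 | dimethyl malonate | COC(=O)CC(=O)OC | starting material
7 | dimethyl 2-[(3S)-4-[(tert-butyldimethylsilyl)oxy]-7-chloro-1-oxoheptan-3-yl]propanedioate (both C4 epimers) | O=CC[C@@H](C(C(=O)OC)C(=O)OC)C(CCCCl)O[Si](C)(C)C(C)(C)C | intermediate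
8 | dimethyl 2-[(3S)-4-[(tert-butyldimethylsilyl)oxy]-7-chloro-1,1-diethoxyheptan-3-yl]propanedioate (both C4 epimers) | CCOC(C[C@@H](C(C(=O)OC)C(=O)OC)C(CCCCl)O[Si](C)(C)C(C)(C)C)OCC | intermediate
9 | dimethyl (2S)-3-[(tert-butyldimethylsilyl)oxy]-2-(2,2-diethoxyethyl)cyclohexane-1,1-dicarboxylate (both C3 epimers) | CCOC(C[C@@H]1C(O[Si](C)(C)C(C)(C)C)CCCC1(C(=O)OC)C(=O)OC)OCC | intermediate
10 | dimethyl (2S)-2-(2,2-diethoxyethyl)-3-hydroxycyclohexane-1,1-dicarboxylate (both C3 epimers) | CCOC(C[C@@H]1C(O)CCCC1(C(=O)OC)C(=O)OC)OCC | intermediate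
11 | dimethyl (2S)-2-(2,2-diethoxyethyl)-3-oxocyclohexane-1,1-dicarboxylate | CCOC(C[C@@H]1C(=O)CCCC1(C(=O)OC)C(=O)OC)OCC | intermediate
12 | dimethyl (2R)-2-(2,2-diethoxyethyl)-3-methylidenecyclohexane-1,1-dicarboxylate | CCOC(C[C@@H]1C(=C)CCCC1(C(=O)OC)C(=O)OC)OCC | intermediate
13 | dimethyl (2R)-3-methylidene-2-(2-oxoethyl)cyclohexane-1,1-dicarboxylate | O=CC[C@@H]1C(=C)CCCC1(C(=O)OC)C(=O)OC | intermediate
14 | pent-3-yn-1-ol | CC#CCCO | starting material
15 | (pent-3-yn-1-yloxy)tri(propan-2-yl)silane | CC#CCCO[Si](C(C)C)(C(C)C)C(C)C | intermediate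
16 | chloro[(2E)-5-{[tri(propan-2-yl)silyl]oxy}pent-2-en-2-yl]zirconocene | C/C(=C\CCO[Si](C(C)C)(C(C)C)C(C)C)[Zr](Cl)(C1C=CC=C1)C1C=CC=C1 | intermediate
17 | {[(3E)-4-iodopent-3-en-1-yl]oxy}tri(propan-2-yl)silane | C/C(I)=C\CCO[Si](C(C)C)(C(C)C)C(C)C | intermediate
18 | dimethyl (2R)-2-[(3E)-2-hydroxy-3-methyl-6-{[tri(propan-2-yl)silyl]oxy}hex-3-en-1-yl]-3-methylidenecyclohexane-1,1-dicarboxylate (both carbinol epimers) | COC(=O)C1(C(=O)OC)CCCC(=C)[C@H]1CC(O)/C(C)=C/CCO[Si](C(C)C)(C(C)C)C(C)C | intermediate
19 | dimethyl (2R)-3-methylidene-2-[(3E)-3-methyl-2-oxo-6-{[tri(propan-2-yl)silyl]oxy}hex-3-en-1-yl]cyclohexane-1,1-dicarboxylate | COC(=O)C1(C(=O)OC)CCCC(=C)[C@H]1CC(=O)/C(C)=C/CCO[Si](C(C)C)(C(C)C)C(C)C | intermediate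
20 | dimethyl 7-oxo-12-{[tri(propan-2-yl)silyl]oxy}-13,14,15,16-tetranorlabdane-18,19-dioate (5α-H, 8β-H, 9α-H, 10β-CH3) | COC(=O)C1(C(=O)OC)CCC[C@]2(C)[C@@H](CCO[Si](C(C)C)(C(C)C)C(C)C)[C@H](C)C(=O)C[C@@H]12 | intermediate
21 | dimethyl 12-{[tri(propan-2-yl)silyl]oxy}-7-{[(trifluoromethyl)sulfonyl]oxy}-13,14,15,16-tetranorlabd-7-ene-18,19-dioate | COC(=O)C1(C(=O)OC)CCC[C@]2(C)[C@@H](CCO[Si](C(C)C)(C(C)C)C(C)C)C(C)=C(OS(=O)(=O)C(F)(F)F)C[C@@H]12 | intermediate
22 | dimethyl 12-{[tri(propan-2-yl)silyl]oxy}-13,14,15,16-tetranorlabd-7-ene-18,19-dioate | COC(=O)C1(C(=O)OC)CCC[C@]2(C)[C@@H](CCO[Si](C(C)C)(C(C)C)C(C)C)C(C)=CC[C@@H]12 | intermediate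
23 | methyl 12-{[tri(propan-2-yl)silyl]oxy}-13,14,15,16,18-pentanorlabd-7-en-19-oate (both C4 epimers) | COC(=O)C1CCC[C@]2(C)[C@@H](CCO[Si](C(C)C)(C(C)C)C(C)C)C(C)=CC[C@@H]12 | intermediate
24 | lithium enolate of 23 (exocyclic at C4) | [Li]OC(OC)=C1CCC[C@]2(C)[C@@H](CCO[Si](C(C)C)(C(C)C)C(C)C)C(C)=CC[C@@H]12 | intermediate
25 | methyl 12-{[tri(propan-2-yl)silyl]oxy}-13,14,15,16-tetranorlabd-7-en-19-oate (4α-CH3, 4β-CO2CH3) | COC(=O)[C@@]1(C)CCC[C@]2(C)[C@@H](CCO[Si](C(C)C)(C(C)C)C(C)C)C(C)=CC[C@@H]12 | intermediate
26 | 12-{[tri(propan-2-yl)silyl]oxy}-13,14,15,16-tetranorlabd-7-en-19-ol | OC[C@@]1(C)CCC[C@]2(C)[C@@H](CCO[Si](C(C)C)(C(C)C)C(C)C)C(C)=CC[C@@H]12 | intermediate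
27 | angelic acid, (2Z)-2-methylbut-2-enoic acid | C/C=C(/C)C(=O)O | starting material
28 | 12-{[tri(propan-2-yl)silyl]oxy}-13,14,15,16-tetranorlabd-7-en-19-yl (2Z)-2-methylbut-2-enoate | C/C=C(/C)C(=O)OC[C@@]1(C)CCC[C@]2(C)[C@@H](CCO[Si](C(C)C)(C(C)C)C(C)C)C(C)=CC[C@@H]12 | intermediate
29 | 12-hydroxy-13,14,15,16-tetranorlabd-7-en-19-yl (2Z)-2-methylbut-2-enoate | C/C=C(/C)C(=O)OC[C@@]1(C)CCC[C@]2(C)[C@@H](CCO)C(C)=CC[C@@H]12 | intermediate
30 | 12-iodo-13,14,15,16-tetranorlabd-7-en-19-yl (2Z)-2-methylbut-2-enoate | C/C=C(/C)C(=O)OC[C@@]1(C)CCC[C@]2(C)[C@@H](CCI)C(C)=CC[C@@H]12 | intermediate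
31 | but-2-ynoic acid | CC#CC(=O)O | starting material
32 | (2Z)-3-iodobut-2-enoic acid | C/C(I)=C/C(=O)O | intermediate
33 | 2-(trimethylsilyl)ethyl (2Z)-3-iodobut-2-enoate | C/C(I)=C/C(=O)OCC[Si](C)(C)C | intermediate
34 | {19-[(2Z)-2-methylbut-2-enoyloxy]-13,14,15,16-tetranorlabd-7-en-12-yl}zinc iodide | C/C=C(/C)C(=O)OC[C@@]1(C)CCC[C@]2(C)[C@@H](CC[Zn]I)C(C)=CC[C@@H]12 | intermediate
35 | 2-(trimethylsilyl)ethyl (13Z)-19-{[(2Z)-2-methylbut-2-enoyl]oxy}labda-7,13-dien-15-oate | C/C=C(/C)C(=O)OC[C@@]1(C)CCC[C@]2(C)[C@@H](CC/C(C)=C\C(=O)OCC[Si](C)(C)C)C(C)=CC[C@@H]12 | intermediate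
36 | (13Z)-19-{[(2Z)-2-methylbut-2-enoyl]oxy}labda-7,13-dien-15-oic acid, (4S,5R,9S,10R); (2Z)-3-methyl-5-[(1S,4aR,5S,8aR)-2,5,8a-trimethyl-5-({[(2Z)-2-methylbut-2-enoyl]oxy}methyl)-1,4,4a,5,6,7,8,8a-octahydronaphthalen-1-yl]pent-2-enoic acid | C/C=C(/C)C(=O)OC[C@@]1(C)CCC[C@]2(C)[C@@H](CC/C(C)=C\C(=O)O)C(C)=CC[C@@H]12 | target

## Step count and least certain steps

Total: 25 steps. Longest linear sequence: 21 steps (steps 1–8, 11–21, 24 and 25, from 4-chlorobutanal).

**Step 13 (key step).** The closure onto a β-substituted, α-methyl enone is slow for a radical cyclisation. The iron hydride may therefore reduce the enone or quench the C10 radical before ring B forms, and a less ordered transition state could leak to the cis-fused decalin. Fallback: set out from 19 and add HCl across the exocyclic alkene (HCl in dioxane/CH2Cl2, −20 °C) to give the tertiary chloride F1. The same C10 radical is then generated by chlorine abstraction with Bu3SnH/AIBN under slow addition in toluene at 110 °C. No metal hydride is present and the stannane concentration can be held low enough for the cyclisation to win. The route is rejoined at 20.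

**Step 4.** The enal is γ-branched and carries a bulky silyloxy group on a racemic carbon. Iminium formation and malonate attack may be slow, facial selectivity may be poor for the mismatched C10 epimer, and the silyloxy group may be lost through a dienamine. Fallback: from 5, Luche reduction (NaBH4, CeCl3) gives the allylic alcohol F2 and methyl chloroformate/pyridine gives the allylic methyl carbonate F3. Allylic alkylation of dimethyl malonate with [Ir(cod)Cl]2 and a chiral phosphoramidite ligand then forms the C4–C5 bond at the branched position, giving the vinyl malonate F4. Hydroboration–oxidation (9-BBN; NaBO3) gives the primary alcohol F5. Dess–Martin oxidation leads to aldehyde 7, which is acetalised as in step 4 to rejoin the route at 8.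

**Step 8.** At the ketone stage C5 is the only stereocentre and is α to the carbonyl, so any enolisation racemises the material. The Lewis-acidic titanium/zinc mixture may also open the acetal early and expose the aldehyde to methylenation. Fallback: from 11, add Me3SiCH2MgCl/CeCl3 (THF, −78 °C), a non-basic organocerium addition, to give the β-hydroxysilane F6. Aqueous HF in MeCN then effects the Peterson elimination and cleaves the acetal in one operation, rejoining the route at 13.

**Step 14.** Enolisation may go partly towards C6, giving the regioisomeric enol triflate and, after step 15, the C6=C7 alkene; any adventitious base could trigger retro-Michael opening of ring A. Fallback: fix the regiochemistry at an isolable intermediate. From 20, equilibrating silylation (TMSCl, NaI, Et3N, MeCN) gives the more substituted trimethylsilyl enol ether F7, which can be purified. Fluoride-mediated transfer with CsF/PhNTf2 in DME then converts it regiospecifically into 21.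

**Step 17.** The hindered enolate may form slowly, and the facial selectivity of methylation may be incomplete, leaving the 4-epimer. Fallback: distinguish the two esters of 22 by accessibility instead. KOH in aqueous methanol hydrolyses only the equatorial ester to give the half-acid F8. Mixed-anhydride activation (i-BuOCOCl, N-methylmorpholine) and NaBH4 give the hydroxy ester F9. 1,1′-Thiocarbonyldiimidazole gives the imidazolylthiocarbonate F10, and Bu3SnH/AIBN (toluene, 110 °C) removes the oxygen, rejoining the route at 25.

**Step 19.** Acylation of the axial neopentyl alcohol is slow, and prolonged heating may isomerise the angelate to the tiglate. Fallback: build the (Z)-alkene on the ester. From 26, DCC/DMAP coupling with 2-[bis(2,2,2-trifluoroethoxy)phosphoryl]propanoic acid gives the phosphonate ester F11. Still–Gennari olefination with acetaldehyde (KHMDS, 18-crown-6, THF, −78 °C) then forms the (Z)-2-methylbut-2-enoate and rejoins the route at 28.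

## Further compounds

F1 | step 13 | dimethyl (2S)-3-chloro-3-methyl-2-[(3E)-3-methyl-2-oxo-6-{[tri(propan-2-yl)silyl]oxy}hex-3-en-1-yl]cyclohexane-1,1-dicarboxylate (both C3 epimers) | COC(=O)C1(C(=O)OC)CCCC(C)(Cl)[C@H]1CC(=O)/C(C)=C/CCO[Si](C(C)C)(C(C)C)C(C)C
F2 | step 4 | (2E)-4-[(tert-butyldimethylsilyl)oxy]-7-chlorohept-2-en-1-ol | OC/C=C/C(CCCCl)O[Si](C)(C)C(C)(C)C
F3 | step 4 | (2E)-4-[(tert-butyldimethylsilyl)oxy]-7-chlorohept-2-en-1-yl methyl carbonate | COC(=O)OC/C=C/C(CCCCl)O[Si](C)(C)C(C)(C)C
F4 | step 4 | dimethyl 2-[(3S)-4-[(tert-butyldimethylsilyl)oxy]-7-chlorohept-1-en-3-yl]propanedioate | C=C[C@@H](C(C(=O)OC)C(=O)OC)C(CCCCl)O[Si](C)(C)C(C)(C)C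
F5 | step 4 | dimethyl 2-[(3S)-4-[(tert-butyldimethylsilyl)oxy]-7-chloro-1-hydroxyheptan-3-yl]propanedioate | OCC[C@@H](C(C(=O)OC)C(=O)OC)C(CCCCl)O[Si](C)(C)C(C)(C)C
F6 | step 8 | dimethyl (2S)-2-(2,2-diethoxyethyl)-3-hydroxy-3-[(trimethylsilyl)methyl]cyclohexane-1,1-dicarboxylate (both C3 epimers) | CCOC(C[C@@H]1C(O)(C[Si](C)(C)C)CCCC1(C(=O)OC)C(=O)OC)OCC
F7 | step 14 | dimethyl 12-{[tri(propan-2-yl)silyl]oxy}-7-[(trimethylsilyl)oxy]-13,14,15,16-tetranorlabd-7-ene-18,19-dioate | COC(=O)C1(C(=O)OC)CCC[C@]2(C)[C@@H](CCO[Si](C(C)C)(C(C)C)C(C)C)C(C)=C(O[Si](C)(C)C)C[C@@H]12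
F8 | step 17 | 19-methoxy-19-oxo-12-{[tri(propan-2-yl)silyl]oxy}-13,14,15,16-tetranorlabd-7-en-18-oic acid (4α-CO2H, 4β-CO2CH3) | COC(=O)[C@@]1(C(=O)O)CCC[C@]2(C)[C@@H](CCO[Si](C(C)C)(C(C)C)C(C)C)C(C)=CC[C@@H]12
F9 | step 17 | methyl 18-hydroxy-12-{[tri(propan-2-yl)silyl]oxy}-13,14,15,16-tetranorlabd-7-en-19-oate | COC(=O)[C@@]1(CO)CCC[C@]2(C)[C@@H](CCO[Si](C(C)C)(C(C)C)C(C)C)C(C)=CC[C@@H]12
F10 | step 17 | methyl 18-[(1H-imidazol-1-ylcarbonothioyl)oxy]-12-{[tri(propan-2-yl)silyl]oxy}-13,14,15,16-tetranorlabd-7-en-19-oate | COC(=O)[C@@]1(COC(=S)n3ccnc3)CCC[C@]2(C)[C@@H](CCO[Si](C(C)C)(C(C)C)C(C)C)C(C)=CC[C@@H]12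
F11 | step 19 | 12-{[tri(propan-2-yl)silyl]oxy}-13,14,15,16-tetranorlabd-7-en-19-yl 2-[bis(2,2,2-trifluoroethoxy)phosphoryl]propanoate | CC(C(=O)OC[C@@]1(C)CCC[C@]2(C)[C@@H](CCO[Si](C(C)C)(C(C)C)C(C)C)C(C)=CC[C@@H]12)P(=O)(OCC(F)(F)F)OCC(F)(F)F
A1 | alternative 1 | (6R)-6-[(2E)-5-{[tert-butyl(dimethyl)silyl]oxy}pent-2-en-2-yl]-3-methyloxan-2-one (either C3 epimer) | CC1CC[C@@H](OC1=O)/C(C)=C/CCO[Si](C)(C)C(C)(C)C
A2 | alternative 1 | (1S,2R)-2-(2-{[tert-butyl(dimethyl)silyl]oxy}ethyl)-1,3-dimethylcyclohex-3-ene-1-carboxylic acid | OC(=O)[C@@]1(C)CCC=C(C)[C@H]1CCO[Si](C)(C)C(C)(C)C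
A3 | alternative 2 | (2E,5Z,7S,8E)-2-{[(4-methoxyphenyl)methoxy]methyl}-6,8-dimethyl-7-(2-{[tri(propan-2-yl)silyl]oxy}ethyl)undeca-2,5,8,10-tetraenal | C=C/C=C(C)/[C@@H](CCO[Si](C(C)C)(C(C)C)C(C)C)/C(C)=C\C/C=C(/C=O)COCc1ccc(OC)cc1
A4 | alternative 2 | 19-[(4-methoxyphenyl)methoxy]-12-{[tri(propan-2-yl)silyl]oxy}-13,14,15,16-tetranorlabda-1,7-dien-18-al (trans-fused) | COc1ccc(COC[C@@]2(C=O)CC=C[C@]3(C)[C@@H](CCO[Si](C(C)C)(C(C)C)C(C)C)C(C)=CC[C@@H]23)cc1
A5 | alternative 3 | 2,6-dimethylcyclohexa-2,5-diene-1,4-dione | CC1=CC(=O)C=C(C)C1=O
A6 | alternative 3 | tert-butyl(dimethyl){[(2Z)-2-methylpenta-2,4-dien-1-yl]oxy}silane | C=C/C=C(C)\CO[Si](C)(C)C(C)(C)C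
A7 | alternative 3 | cis-fused 5-({[tert-butyl(dimethyl)silyl]oxy}methyl)-2,5,8a-trimethyl-4a,5,8,8a-tetrahydronaphthalene-1,4-dione | CC(C)(C)[Si](C)(C)OC[C@@]1(C)C=CC[C@]2(C)C(=O)C(C)=CC(=O)[C@H]12
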